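**Plan**

- Cuts, in retrosynthetic order: the three aryl O–Si bonds; the aryl–carbinol bond on the C5 arm (aldehyde + arylzinc); the styrene C=C (Julia–Kocienski); the C3–CH2 bond (exocyclic C=C made from a C3 ketone); the ring O1–C6 bond (ring expansion of a furan); the furyl–carbinol bond that becomes C2–C3 (2-furylzinc + aryl aldehyde).
- Enabling feature: O1, C2 with its aryl group, and C3–C6 of the oxane are a masked aryl 2-furyl carbinol whose furan C4 already bears the one-carbon arm of C5. All ring stereocentres can therefore be set on one flat pyranone.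
- Forward order: 2-bromo-4-substituted furan → (S)-aryl furyl carbinol → NBS ring expansion (the only ring formed) → C6 deoxygenation → Wittig at C3 → hydrogenation → sulfone → styrene → C5 arm oxidised and arylated → desilylation.
- Stereochemistry: C2 from a (+)-MIB-catalysed furyl transfer to 4-(TIPSO)benzaldehyde; C3 and C5 from hydrogenation of the flat dienoate anti to the C2 aryl group (all-cis); the carbinol from a (−)-MIB-catalysed aryl transfer; the E alkene from pairing an alkyl sulfone with an aryl aldehyde.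
- Protection: the primary alcohol as an acid-labile TBS ether, the phenols as TIPS ethers kept to the end.

Key step: step 5

Abbreviations: TBSOCH2 = (tert-butyldimethylsilyloxy)methyl; TIPSO = triisopropylsilyloxy; (−)-MIB = (2S)-3-exo-morpholinoisoborneol; (+)-MIB = its enantiomer, (2R)-3-exo-morpholinoisoborneol.

Remark: all ring compounds are named with the oxane locants of the target (O1, C2 aryl, C3 long arm, C5 short arm, C6 OCH2), so CIP letters change where substituent priorities change although no centre is inverted; 5-bromofuran-3-carboxylic acid is taken as a catalogue compound; (−)-MIB is assumed to send the zinc-bound carbon group to the Si face of an aldehyde, as in its dialkylzinc additions, and (+)-MIB to the Re face.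

**Route**

Step 1
Reactants: 1 5-bromofuran-3-carboxylic acid
Product: 2 (5-bromofuran-3-yl)methanol
Conditions: BH3·THF, THF, 0 °C → rt
Reagents that add atoms: none
Why: Borane reduction of a carboxylic acid runs through the acyloxyborane and is chemoselective, so the furan C–Br bond that later fixes the site of metalation is left alone.

Step 2
Reactants: 2 (5-bromofuran-3-yl)methanol
Product: 3 [(5-bromofuran-3-yl)methoxy](tert-butyl)dimethylsilane
Conditions: TBSCl, imidazole, CH2Cl2, rt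
Reagents that add atoms: tert-butyl(chloro)dimethylsilane, CC(C)(C)[Si](C)(C)Cl
Why: Imidazole-promoted silylation of a primary alcohol, chosen because an alkyl TBS ether can later be removed with acid while aryl TIPS ethers stay.

Step 3
Reactants: 4 4-hydroxybenzaldehyde
Product: 5 4-(TIPSO)benzaldehyde
Conditions: TIPSCl, imidazole, DMF, rt
Reagents that add atoms: chlorotri(propan-2-yl)silane, CC(C)[Si](Cl)(C(C)C)C(C)C
Why: Silylation of a phenol; the bulky TIPS group is chosen so that the para-formyl aryl silyl ether withstands both the organozinc addition and the strongly basic olefination in which this aldehyde is used.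

Step 4
Reactants: 3 [(5-bromofuran-3-yl)methoxy](tert-butyl)dimethylsilane; 5 4-(TIPSO)benzaldehyde
Product: 9 (S)-[4-(TBSOCH2)furan-2-yl][4-(TIPSO)phenyl]methanol, via 2-furyllithium 6 (not isolated), via 2-furylzinc chloride 7 (not isolated), via butyl(2-furyl)zinc 8 (not isolated)
Conditions: 3, n-BuLi, t-BuOMe, −78 °C; ZnCl2, −78 → 0 °C; n-BuLi; N,N,N′,N′-tetraethylethylenediamine, (+)-MIB (5 mol%), toluene; then 5, 0 °C
Reagents that add atoms: none
Why: Amino-alcohol-catalysed enantioselective heteroaryl transfer from a mixed heteroaryl(alkyl)zinc to an aromatic aldehyde: bromine–lithium exchange puts the metal only where the bromine was (no C2/C5 ambiguity of a 3-substituted furan), the zinc aminoalkoxide of (+)-MIB should deliver the furyl group to the Re face of the aldehyde and so give the S carbinol, and the diamine ties up LiCl to suppress the racemic background addition.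

Step 5
Reactants: 9 (S)-[4-(TBSOCH2)furan-2-yl][4-(TIPSO)phenyl]methanol
Product: 11 (2S)-5-(TBSOCH2)-6-hydroxy-2-[4-(TIPSO)phenyl]-2H-pyran-3(6H)-one as a mixture of C6 anomers, via Z-ene-dione 10 (not isolated)
Conditions: NBS, NaHCO3, THF/H2O (4:1), 0 °C
Reagents that add atoms: water, O
Why: NBS brominates the free α-carbon of the furan, water adds at the carbinol-bearing α-carbon and loss of bromide opens the ring to the Z-ene-dione 10, in which the former furan oxygen has become the C3 ketone. The carbinol oxygen then adds to the aldehyde carbon in a 6-exo-trig hemiacetalisation that forms the O1–C6 bond and the pyranone ring; this is the Achmatowicz rearrangement, well known for aryl 2-furyl carbinols. C2 is not touched, so its S configuration from step 4 is carried into 11. The only new stereocentre is the hemiacetal carbon C6, which forms as an equilibrating anomeric mixture under thermodynamic control and is deleted in step 6. The step needs oxidation of the furan in preference to the silyloxyarene, which is secured because the 2,4-dialkylfuran is the most electron-rich π system and the phenol is masked as its TIPS ether. The NaHCO3 buffer removes HBr so that the doubly benzylic carbinol does not ionise, and the low temperature and short contact time limit enolisation at C2 of the product.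

Step 6
Reactants: 11 (2S)-5-(TBSOCH2)-6-hydroxy-2-[4-(TIPSO)phenyl]-2H-pyran-3(6H)-one
Product: 12 (2S)-5-(TBSOCH2)-2-[4-(TIPSO)phenyl]-2H-pyran-3(6H)-one
Conditions: Et3SiH, CF3CO2H, CH2Cl2, −40 °C
Reagents that add atoms: none
Why: Ionic hydrogenation of a lactol: the acid ionises the C6 hydroxyl to the ring oxocarbenium ion, which Et3SiH reduces, C2 takes no part, and cold anhydrous acid should spare the alkyl TBS and aryl TIPS ethers.

Step 7
Reactants: 12 (2S)-5-(TBSOCH2)-2-[4-(TIPSO)phenyl]-2H-pyran-3(6H)-one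
Product: 13 ethyl 2-[(2S)-5-(TBSOCH2)-2-[4-(TIPSO)phenyl]-2H-pyran-3(6H)-ylidene]acetate (E/Z mixture at the exocyclic alkene)
Conditions: Ph3P=CHCO2Et, PhCO2H (cat.), toluene, 80 °C
Reagents that add atoms: ethyl (triphenyl-λ5-phosphanylidene)acetate, CCOC(=O)C=P(c1ccccc1)(c1ccccc1)c1ccccc1
Why: Wittig olefination with a stabilised ylide, which is far too weak a base to enolise the ketone toward the acidic C2–H; the α-alkoxy ketone is activated toward addition, the fully substituted β-carbon disfavours conjugate attack, and benzoic acid catalysis keeps the temperature moderate.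

Step 8
Reactants: 13 ethyl 2-[(2S)-5-(TBSOCH2)-2-[4-(TIPSO)phenyl]-2H-pyran-3(6H)-ylidene]acetate
Product: 14 ethyl 2-[(2R,3R,5R)-5-(TBSOCH2)-2-[4-(TIPSO)phenyl]oxan-3-yl]acetate (2,3,5-all-cis)
Conditions: H2 (1 atm), Rh/Al2O3 (5 wt% Rh), EtOAc, rt
Reagents that add atoms: none
Why: Heterogeneous hydrogenation of a conjugated diene ester: allylic strain with the exocyclic alkene holds the C2 aryl group pseudo-axial, so the nearly flat diene should bind the metal by its open face and take up hydrogen at C3 and C5 anti to the aryl group, which sets the 2,3-cis and 2,5-cis relationships in one operation, and rhodium on alumina is used because it has little tendency to cleave allylic or benzylic C–O bonds.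

Step 9
Reactants: 14 ethyl 2-[(2R,3R,5R)-5-(TBSOCH2)-2-[4-(TIPSO)phenyl]oxan-3-yl]acetate
Product: 15 2-[(2R,3R,5R)-5-(TBSOCH2)-2-[4-(TIPSO)phenyl]oxan-3-yl]ethan-1-ol
Conditions: i-Bu2AlH (2.5 equiv), CH2Cl2, −78 → 0 °C
Reagents that add atoms: none
Why: Aluminium hydride reduction of an ester to the primary alcohol; no stereocentre is adjacent to the carbonyl, so none can epimerise.

Step 10
Reactants: 15 2-[(2R,3R,5R)-5-(TBSOCH2)-2-[4-(TIPSO)phenyl]oxan-3-yl]ethan-1-ol
Product: 16 5-({2-[(2R,3R,5R)-5-(TBSOCH2)-2-[4-(TIPSO)phenyl]oxan-3-yl]ethyl}sulfanyl)-1-phenyl-1H-tetrazole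
Conditions: 1-phenyl-1H-tetrazole-5-thiol, PPh3, DIAD, THF, 0 °C → rt
Reagents that add atoms: 1-phenyl-1H-tetrazole-5-thiol, Sc1nnnn1-c1ccccc1
Why: Mitsunobu reaction, in which the acidic heteroaryl thiol displaces the activated primary alkoxyphosphonium ion to give the sulfide.

Step 11
Reactants: 16 5-({2-[(2R,3R,5R)-5-(TBSOCH2)-2-[4-(TIPSO)phenyl]oxan-3-yl]ethyl}sulfanyl)-1-phenyl-1H-tetrazole
Product: 17 5-({2-[(2R,3R,5R)-5-(TBSOCH2)-2-[4-(TIPSO)phenyl]oxan-3-yl]ethyl}sulfonyl)-1-phenyl-1H-tetrazole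
Conditions: (NH4)6Mo7O24·4H2O (10 mol%), H2O2 (30% aq.), EtOH, 0 °C → rt
Reagents that add atoms: hydrogen peroxide, OO
Why: Molybdate-catalysed oxidation of a sulfide to the sulfone with hydrogen peroxide, the usual preparation of Julia–Kocienski sulfones, which tolerates silyl ethers and is run before any alkene is present.

Step 12
Reactants: 17 5-({2-[(2R,3R,5R)-5-(TBSOCH2)-2-[4-(TIPSO)phenyl]oxan-3-yl]ethyl}sulfonyl)-1-phenyl-1H-tetrazole; 5 4-(TIPSO)benzaldehyde
Product: 18 (2R,3S,5R)-5-(TBSOCH2)-2-[4-(TIPSO)phenyl]-3-{(2E)-3-[4-(TIPSO)phenyl]prop-2-en-1-yl}oxane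
Conditions: KN(SiMe3)2 added to 17 + 5, DME, −60 °C → rt
Reagents that add atoms: none
Why: Julia–Kocienski olefination: the metalated alkyl tetrazolyl sulfone adds to the non-enolisable aromatic aldehyde and Smiles rearrangement with loss of SO2 and the tetrazolone gives the alkene, a pairing (alkyl sulfone, aryl aldehyde) that should strongly favour the E isomer.

Step 13
Reactants: 18 (2R,3S,5R)-5-(TBSOCH2)-2-[4-(TIPSO)phenyl]-3-{(2E)-3-[4-(TIPSO)phenyl]prop-2-en-1-yl}oxane
Product: 19 [(2R,3S,5S)-2-[4-(TIPSO)phenyl]-3-{(2E)-3-[4-(TIPSO)phenyl]prop-2-en-1-yl}oxan-5-yl]methanol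
Conditions: camphor-10-sulfonic acid (10 mol%), MeOH/CH2Cl2 (1:1), 0 °C
Reagents that add atoms: none
Why: Acid-catalysed methanolysis of a silyl ether: the primary alkyl TBS ether is far more acid-labile than the aryl TIPS ethers, so only the C5 arm should be unmasked, and catalytic acid at 0 °C should not add methanol to the styrene.

Step 14
Reactants: 19 [(2R,3S,5S)-2-[4-(TIPSO)phenyl]-3-{(2E)-3-[4-(TIPSO)phenyl]prop-2-en-1-yl}oxan-5-yl]methanol
Product: 20 (2R,3S,5R)-2-[4-(TIPSO)phenyl]-3-{(2E)-3-[4-(TIPSO)phenyl]prop-2-en-1-yl}oxane-5-carbaldehyde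
Conditions: Dess–Martin periodinane, NaHCO3, CH2Cl2, 0 °C → rt
Reagents that add atoms: none
Why: Dess–Martin oxidation of a primary alcohol under bicarbonate buffer, neutral conditions that should neither epimerise the α-stereocentre C5 nor touch the electron-rich styrene.

Step 15
Reactants: 21 4-bromophenol
Product: 22 (4-bromophenoxy)tri(propan-2-yl)silane
Conditions: TIPSCl, imidazole, DMF, rt
Reagents that add atoms: chlorotri(propan-2-yl)silane, CC(C)[Si](Cl)(C(C)C)C(C)C
Why: Silylation of a phenol; the aryl TIPS ether tolerates the bromine–lithium exchange and the zinc reagents of the next step.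

Step 16
Reactants: 22 (4-bromophenoxy)tri(propan-2-yl)silane; 20 (2R,3S,5R)-2-[4-(TIPSO)phenyl]-3-{(2E)-3-[4-(TIPSO)phenyl]prop-2-en-1-yl}oxane-5-carbaldehyde
Product: 26 (R)-[(2R,3S,5R)-2-[4-(TIPSO)phenyl]-3-{(2E)-3-[4-(TIPSO)phenyl]prop-2-en-1-yl}oxan-5-yl][4-(TIPSO)phenyl]methanol, via aryllithium 23 (not isolated), via arylzinc chloride 24 (not isolated), via aryl(butyl)zinc 25 (not isolated)
Conditions: 22, n-BuLi, t-BuOMe, −78 °C; ZnCl2, 0 °C; n-BuLi; N,N,N′,N′-tetraethylethylenediamine, (−)-MIB (10 mol%), toluene; then 20, 0 °C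
Reagents that add atoms: none
Why: Amino-alcohol-catalysed enantioselective aryl transfer from a mixed aryl(alkyl)zinc, here to an α-branched aliphatic aldehyde: (−)-MIB should send the aryl group to the Si face of the formyl group, which corresponds to the R carbinol, and because the ring imposes only a weak facial bias the catalyst should decide the new stereocentre while the weakly basic zinc reagent leaves C5 unepimerised.

Step 17
Reactants: 26 (R)-[(2R,3S,5R)-2-[4-(TIPSO)phenyl]-3-{(2E)-3-[4-(TIPSO)phenyl]prop-2-en-1-yl}oxan-5-yl][4-(TIPSO)phenyl]methanol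
Product: 27 4-[(1E)-3-{(2R,3S,5R)-5-[(R)-hydroxy(4-hydroxyphenyl)methyl]-2-(4-hydroxyphenyl)oxan-3-yl}prop-1-en-1-yl]phenol (CNP0182155.1)
Conditions: Bu4NF, AcOH, THF, 0 °C
Reagents that add atoms: none
Why: Fluoride desilylation of the three aryl silyl ethers; the acetic acid buffer keeps the medium near neutral so that the p-hydroxybenzylic alcohol should not ionise to a quinone methide and the styrene is left alone.

**Compound list**

1 | 5-bromofuran-3-carboxylic acid | OC(=O)c1coc(Br)c1 | starting material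
2 | (5-bromofuran-3-yl)methanol | OCc1coc(Br)c1 | intermediate
3 | [(5-bromofuran-3-yl)methoxy](tert-butyl)dimethylsilane | CC(C)(C)[Si](C)(C)OCc1coc(Br)c1 | intermediate
4 | 4-hydroxybenzaldehyde | O=Cc1ccc(O)cc1 | starting material
5 | 4-(TIPSO)benzaldehyde | O=Cc1ccc(O[Si](C(C)C)(C(C)C)C(C)C)cc1 | intermediate
6 | [4-(TBSOCH2)furan-2-yl]lithium (not isolated) | [Li]c1cc(CO[Si](C)(C)C(C)(C)C)co1 | intermediate
7 | chloro[4-(TBSOCH2)furan-2-yl]zinc (not isolated) | Cl[Zn]c1cc(CO[Si](C)(C)C(C)(C)C)co1 | intermediate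
8 | butyl[4-(TBSOCH2)furan-2-yl]zinc (not isolated) | CCCC[Zn]c1cc(CO[Si](C)(C)C(C)(C)C)co1 | intermediate
9 | (S)-[4-(TBSOCH2)furan-2-yl][4-(TIPSO)phenyl]methanol | O[C@H](c1cc(CO[Si](C)(C)C(C)(C)C)co1)c1ccc(O[Si](C(C)C)(C(C)C)C(C)C)cc1 | intermediate
10 | (2Z,5S)-2-(TBSOCH2)-5-hydroxy-4-oxo-5-[4-(TIPSO)phenyl]pent-2-enal (not isolated) | O[C@@H](c1ccc(O[Si](C(C)C)(C(C)C)C(C)C)cc1)C(=O)/C=C(C=O)/CO[Si](C)(C)C(C)(C)C | intermediate
11 | (2S)-5-(TBSOCH2)-6-hydroxy-2-[4-(TIPSO)phenyl]-2H-pyran-3(6H)-one (C6 anomers) | O=C1C=C(CO[Si](C)(C)C(C)(C)C)C(O)O[C@H]1c1ccc(O[Si](C(C)C)(C(C)C)C(C)C)cc1 | intermediate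
12 | (2S)-5-(TBSOCH2)-2-[4-(TIPSO)phenyl]-2H-pyran-3(6H)-one | O=C1C=C(CO[Si](C)(C)C(C)(C)C)CO[C@H]1c1ccc(O[Si](C(C)C)(C(C)C)C(C)C)cc1 | intermediate
13 | ethyl 2-[(2S)-5-(TBSOCH2)-2-[4-(TIPSO)phenyl]-2H-pyran-3(6H)-ylidene]acetate (E/Z mixture) | CCOC(=O)C=C1C=C(CO[Si](C)(C)C(C)(C)C)CO[C@H]1c1ccc(O[Si](C(C)C)(C(C)C)C(C)C)cc1 | intermediate
14 | ethyl 2-[(2R,3R,5R)-5-(TBSOCH2)-2-[4-(TIPSO)phenyl]oxan-3-yl]acetate (all-cis) | CCOC(=O)C[C@H]1C[C@@H](CO[Si](C)(C)C(C)(C)C)CO[C@H]1c1ccc(O[Si](C(C)C)(C(C)C)C(C)C)cc1 | intermediate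
15 | 2-[(2R,3R,5R)-5-(TBSOCH2)-2-[4-(TIPSO)phenyl]oxan-3-yl]ethan-1-ol | OCC[C@H]1C[C@@H](CO[Si](C)(C)C(C)(C)C)CO[C@H]1c1ccc(O[Si](C(C)C)(C(C)C)C(C)C)cc1 | intermediate
16 | 5-({2-[(2R,3R,5R)-5-(TBSOCH2)-2-[4-(TIPSO)phenyl]oxan-3-yl]ethyl}sulfanyl)-1-phenyl-1H-tetrazole | c1ccc(cc1)-n1nnnc1SCC[C@H]1C[C@@H](CO[Si](C)(C)C(C)(C)C)CO[C@H]1c1ccc(O[Si](C(C)C)(C(C)C)C(C)C)cc1 | intermediate
17 | 5-({2-[(2R,3R,5R)-5-(TBSOCH2)-2-[4-(TIPSO)phenyl]oxan-3-yl]ethyl}sulfonyl)-1-phenyl-1H-tetrazole | O=S(=O)(CC[C@H]1C[C@@H](CO[Si](C)(C)C(C)(C)C)CO[C@H]1c1ccc(O[Si](C(C)C)(C(C)C)C(C)C)cc1)c1nnnn1-c1ccccc1 | intermediate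
18 | (2R,3S,5R)-5-(TBSOCH2)-2-[4-(TIPSO)phenyl]-3-{(2E)-3-[4-(TIPSO)phenyl]prop-2-en-1-yl}oxane | CC(C)[Si](C(C)C)(C(C)C)Oc1ccc(/C=C/C[C@H]2C[C@@H](CO[Si](C)(C)C(C)(C)C)CO[C@H]2c2ccc(O[Si](C(C)C)(C(C)C)C(C)C)cc2)cc1 | intermediate
19 | [(2R,3S,5S)-2-[4-(TIPSO)phenyl]-3-{(2E)-3-[4-(TIPSO)phenyl]prop-2-en-1-yl}oxan-5-yl]methanol | CC(C)[Si](C(C)C)(C(C)C)Oc1ccc(/C=C/C[C@H]2C[C@@H](CO)CO[C@H]2c2ccc(O[Si](C(C)C)(C(C)C)C(C)C)cc2)cc1 | intermediate
20 | (2R,3S,5R)-2-[4-(TIPSO)phenyl]-3-{(2E)-3-[4-(TIPSO)phenyl]prop-2-en-1-yl}oxane-5-carbaldehyde | CC(C)[Si](C(C)C)(C(C)C)Oc1ccc(/C=C/C[C@H]2C[C@@H](C=O)CO[C@H]2c2ccc(O[Si](C(C)C)(C(C)C)C(C)C)cc2)cc1 | intermediate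
21 | 4-bromophenol | Oc1ccc(Br)cc1 | starting material
22 | (4-bromophenoxy)tri(propan-2-yl)silane | CC(C)[Si](Oc1ccc(Br)cc1)(C(C)C)C(C)C | intermediate
23 | [4-(TIPSO)phenyl]lithium (not isolated) | [Li]c1ccc(O[Si](C(C)C)(C(C)C)C(C)C)cc1 | intermediate
24 | chloro[4-(TIPSO)phenyl]zinc (not isolated) | Cl[Zn]c1ccc(O[Si](C(C)C)(C(C)C)C(C)C)cc1 | intermediate
25 | butyl[4-(TIPSO)phenyl]zinc (not isolated) | CCCC[Zn]c1ccc(O[Si](C(C)C)(C(C)C)C(C)C)cc1 | intermediate
26 | (R)-[(2R,3S,5R)-2-[4-(TIPSO)phenyl]-3-{(2E)-3-[4-(TIPSO)phenyl]prop-2-en-1-yl}oxan-5-yl][4-(TIPSO)phenyl]methanol | CC(C)[Si](C(C)C)(C(C)C)Oc1ccc(/C=C/C[C@H]2C[C@@H]([C@@H](O)c3ccc(O[Si](C(C)C)(C(C)C)C(C)C)cc3)CO[C@H]2c2ccc(O[Si](C(C)C)(C(C)C)C(C)C)cc2)cc1 | intermediate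
27 | 4-[(1E)-3-{(2R,3S,5R)-5-[(R)-hydroxy(4-hydroxyphenyl)methyl]-2-(4-hydroxyphenyl)oxan-3-yl}prop-1-en-1-yl]phenol | Oc1ccc(/C=C/C[C@H]2C[C@@H]([C@@H](O)c3ccc(O)cc3)CO[C@H]2c2ccc(O)cc2)cc1 | target

**Step count**

Total steps: 17. Longest linear sequence: 15 steps (steps 1, 2, 4–14, 16 and 17); steps 3 and 15 prepare the aldehyde 5 and the aryl bromide 22.

**Steps most likely to fail**

Step 8, hydrogenation of the dienoate. The remote C5 alkene carbon may be discriminated too weakly, the double bonds may migrate on the metal before they are saturated, or the allylic and benzylic C–O bonds may be hydrogenolysed. The fallback separates the two reductions and saturates the ring alkene with a hydride reagent before the olefination. Setting out from enone 12, conjugate reduction with [(Ph3P)CuH]6 in toluene at room temperature should deliver hydride to C5 anti to the pseudo-axial aryl group. Protonation of the copper enolate then gives the 2,5-cis ketone (2S,5R)-5-(TBSOCH2)-2-[4-(TIPSO)phenyl]oxan-3-one F1, and a minor C5 epimer can be removed by chromatography at this stage. The stabilised ylide of step 7 then gives the exocyclic enoate ethyl 2-[(2R,5R)-5-(TBSOCH2)-2-[4-(TIPSO)phenyl]oxan-3-ylidene]acetate F2. Hydrogenation of this single alkene over Rh/Al2O3, now controlled only by the adjacent aryl group, comes back to the route at ester 14.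

Step 7, Wittig olefination. Addition of the stabilised ylide to the cross-conjugated ketone may be slow, prolonged heating may erode C2 by enolisation, or the exocyclic double bond may drift into the ring. The fallback adds the two carbons as a zinc enolate, which does not deprotonate C2–H, and forms the alkene in a separate dehydration. Setting out from enone 12, a Reformatsky reaction in Barbier mode (ethyl bromoacetate and activated Zn dust in THF) should add to the ketone anti to the aryl group. This gives the tertiary β-hydroxy ester ethyl 2-[(2S)-5-(TBSOCH2)-3-hydroxy-2-[4-(TIPSO)phenyl]-3,6-dihydro-2H-pyran-3-yl]acetate F3. Syn-elimination with methyl N-(triethylammoniosulfonyl)carbamate in toluene at 50 °C can involve only the CH2CO2Et hydrogens, because the C2 hydrogen lies trans to the hydroxyl group, and comes back to the route at dienoate 13.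

Step 16, late aryl transfer. Catalyst control may be mismatched with the bias of the C5 stereocentre, or the α-branched aldehyde may epimerise in the presence of the amine additives; either lowers the diastereomeric purity of the carbinol. The fallback sets the carbinol configuration by reduction instead of addition. Setting out from aldehyde 20, aryllithium 23 (from 22 and n-BuLi in THF) is added at −78 °C without stereocontrol to give [(2R,3S,5R)-2-[4-(TIPSO)phenyl]-3-{(2E)-3-[4-(TIPSO)phenyl]prop-2-en-1-yl}oxan-5-yl][4-(TIPSO)phenyl]methanol F4 as a mixture of carbinol epimers. Buffered Dess–Martin oxidation gives the aryl ketone [(2R,3S,5R)-2-[4-(TIPSO)phenyl]-3-{(2E)-3-[4-(TIPSO)phenyl]prop-2-en-1-yl}oxan-5-yl][4-(TIPSO)phenyl]methanone F5. Corey–Bakshi–Shibata reduction with BH3·SMe2 and 1-methyl-3,3-diphenyltetrahydro-1H,3H-pyrrolo[1,2-c][1,3,2]oxazaborole (the enantiomer that gives the R carbinol), which treats the aryl group as the large substituent, should come back to the route at 26.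

**Further compounds**

F1 | step 8 | (2S,5R)-5-(TBSOCH2)-2-[4-(TIPSO)phenyl]oxan-3-one | O=C1C[C@@H](CO[Si](C)(C)C(C)(C)C)CO[C@H]1c1ccc(O[Si](C(C)C)(C(C)C)C(C)C)cc1
F2 | step 8 | ethyl 2-[(2R,5R)-5-(TBSOCH2)-2-[4-(TIPSO)phenyl]oxan-3-ylidene]acetate (E/Z mixture) | CCOC(=O)C=C1C[C@@H](CO[Si](C)(C)C(C)(C)C)CO[C@H]1c1ccc(O[Si](C(C)C)(C(C)C)C(C)C)cc1
F3 | step 7 | ethyl 2-[(2S)-5-(TBSOCH2)-3-hydroxy-2-[4-(TIPSO)phenyl]-3,6-dihydro-2H-pyran-3-yl]acetate (C3 epimers) | CCOC(=O)CC1(O)C=C(CO[Si](C)(C)C(C)(C)C)CO[C@H]1c1ccc(O[Si](C(C)C)(C(C)C)C(C)C)cc1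
F4 | step 16 | [(2R,3S,5R)-2-[4-(TIPSO)phenyl]-3-{(2E)-3-[4-(TIPSO)phenyl]prop-2-en-1-yl}oxan-5-yl][4-(TIPSO)phenyl]methanol (both carbinol epimers) | CC(C)[Si](C(C)C)(C(C)C)Oc1ccc(/C=C/C[C@H]2C[C@@H](C(O)c3ccc(O[Si](C(C)C)(C(C)C)C(C)C)cc3)CO[C@H]2c2ccc(O[Si](C(C)C)(C(C)C)C(C)C)cc2)cc1
F5 | step 16 | [(2R,3S,5R)-2-[4-(TIPSO)phenyl]-3-{(2E)-3-[4-(TIPSO)phenyl]prop-2-en-1-yl}oxan-5-yl][4-(TIPSO)phenyl]methanone | CC(C)[Si](C(C)C)(C(C)C)Oc1ccc(/C=C/C[C@H]2C[C@@H](C(=O)c3ccc(O[Si](C(C)C)(C(C)C)C(C)C)cc3)CO[C@H]2c2ccc(O[Si](C(C)C)(C(C)C)C(C)C)cc2)cc1
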